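**Retrosynthetic overview**

1. Ring letters: A is the resorcinol ring carrying the styryl group, B the central benzene ring, C the dihydrofuran fused to A (O1, C2, C3, C3a, C7a), D the dihydrofuran fused to B (O1', C2', C3', C3a', C7a'). The target comes from its nona-silyl ether by fluoride, and that from the cis,cis core by acid equilibration at C2 and C2'.
2. Key disconnection: C2–C3 of ring C and, in the same operation, C2'–C3' of ring D, by twofold 1,5 C–H insertion of diaryl carbenes of divalent rhodium generated from an achiral bis-hydrazone that contains neither furan ring; all four stereocentres arise here.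
3. Enabling feature: C3 (C3') is a diarylmethine carbon bonded to C3a (C3a'), an arene carbon flanked by two oxygen-bearing carbons, so it can serve as a donor/donor carbene carbon. C2–H (C2'–H) is alpha to O1 (O1'), benzylic to an ortho,para-dioxygenated ring, and 1,5 to C3 (C3'). Ring A is symmetric about its C3a–C6 axis, so its two oxygens need no regiocontrol.
4. The bis-hydrazone comes from a bis-nitrile by double addition of one aryllithium (both 3,5-dioxygenated phenyl groups at once) and hydrazine exchange. The bis-nitrile comes from two Mitsunobu etherifications (ring B O–CH2–aryl, ring A O–CH2–ring B) and one Heck reaction.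
5. Order of ring formation: no ring is closed before step 15; rings C and D are closed together there, and none afterwards.

Key step: step 15

Assumption: the enantiomer of Rh2(PTAD)4 (PTAD = N-phthaloyl-1-adamantylglycinate) is taken to be the one that gives the (2R,3S)-cis rings; a model insertion should show which this is, and nothing else changes either way.

**Route**

Step 1
Reactants: 1 2,4-dihydroxybenzaldehyde
Product: 2 2,4-bis[(tert-butyldimethylsilyl)oxy]benzaldehyde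
Conditions: TBSCl (2.5 equiv), imidazole (5 equiv), DMF, rt
Reagents that add atoms: tert-butyldimethylsilyl chloride, CC(C)(C)[Si](C)(C)Cl
Why: Imidazole-promoted silylation of both phenols should go to completion with excess reagent, the chelated ortho hydroxyl reacting last.

Step 2
Reactants: 2 2,4-bis[(tert-butyldimethylsilyl)oxy]benzaldehyde
Product: 3 {2,4-bis[(tert-butyldimethylsilyl)oxy]phenyl}methanol
Conditions: NaBH4, THF/MeOH, −20 °C; pH 7 phosphate buffer
Reagents that add atoms: none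
Why: Borohydride reduction of an aryl aldehyde, run cold and quenched at neutral pH so that the ortho silyl group should not migrate to the new alkoxide.

Step 3
Reactants: 4 2,6-dihydroxybenzonitrile
Product: 5 3-formyl-2,6-dihydroxybenzonitrile
Conditions: POCl3, DMF, MeCN, 0 °C to rt; then H2O, 50 °C
Reagents that add atoms: N,N-dimethylformamide, CN(C)C=O; water, O
Why: Vilsmeier–Haack formylation should occur only at C3 (equivalent to C5), which is ortho to one hydroxyl, para to the other and merely meta to the nitrile.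

Step 4
Reactants: 5 3-formyl-2,6-dihydroxybenzonitrile
Product: 6 3-formyl-2-hydroxy-6-[(triisopropylsilyl)oxy]benzonitrile
Conditions: TIPSCl (1.05 equiv), imidazole, CH2Cl2, 0 °C
Reagents that add atoms: triisopropylsilyl chloride, CC(C)[Si](Cl)(C(C)C)C(C)C
Why: Regioselective silylation as in 2,4-dihydroxybenzaldehyde: the hydroxyl para to the formyl group is free and more acidic, whereas the one between nitrile and formyl is held in a hydrogen bond to C=O.

Step 5
Reactants: 6 3-formyl-2-hydroxy-6-[(triisopropylsilyl)oxy]benzonitrile; 3 {2,4-bis[(tert-butyldimethylsilyl)oxy]phenyl}methanol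
Product: 7 2-({2,4-bis[(tert-butyldimethylsilyl)oxy]phenyl}methoxy)-3-formyl-6-[(triisopropylsilyl)oxy]benzonitrile
Conditions: PPh3, DIAD, THF, 0 °C to rt
Reagents that add atoms: none
Why: Mitsunobu etherification of an acidic phenol with a primary benzylic alcohol under neutral conditions that should leave the aryl silyl ethers intact.

Step 6
Reactants: 7 2-({2,4-bis[(tert-butyldimethylsilyl)oxy]phenyl}methoxy)-3-formyl-6-[(triisopropylsilyl)oxy]benzonitrile
Product: 8 2-({2,4-bis[(tert-butyldimethylsilyl)oxy]phenyl}methoxy)-3-(hydroxymethyl)-6-[(triisopropylsilyl)oxy]benzonitrile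
Conditions: NaBH4, THF/MeOH, 0 °C
Reagents that add atoms: none
Why: Chemoselective borohydride reduction of the aldehyde; the nitrile and silyl ethers should not react.

Step 7
Reactants: 9 4-bromo-2,6-difluorobenzonitrile
Product: 10 4-bromo-2,6-dimethoxybenzonitrile
Conditions: NaOMe (2.5 equiv), MeOH/THF, 0 to 50 °C
Reagents that add atoms: sodium methoxide, [Na+].[O-]C
Why: Twofold nucleophilic aromatic substitution; fluoride ortho to the nitrile is displaced far faster than the para bromide.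

Step 8
Reactants: 10 4-bromo-2,6-dimethoxybenzonitrile
Product: 11 4-bromo-2,6-dihydroxybenzonitrile
Conditions: BBr3 (4 equiv), CH2Cl2, −78 °C to rt; then H2O
Reagents that add atoms: none
Why: Boron tribromide cleavage of aryl methyl ethers, to which nitrile and aryl bromide are inert.

Step 9
Reactants: 11 4-bromo-2,6-dihydroxybenzonitrile
Product: 12 4-bromo-2-hydroxy-6-[(triisopropylsilyl)oxy]benzonitrile
Conditions: TIPSCl (1.0 equiv, slow addition), imidazole, DMF, 0 °C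
Reagents that add atoms: triisopropylsilyl chloride, CC(C)[Si](Cl)(C(C)C)C(C)C
Why: Mono-silylation of a symmetric diol, so no regiochemical question arises; diol and bis-ether are separated and recycled.

Step 10
Reactants: 12 4-bromo-2-hydroxy-6-[(triisopropylsilyl)oxy]benzonitrile; 13 tert-butyldimethyl(4-vinylphenoxy)silane
Product: 14 2-hydroxy-4-[(E)-2-{4-[(tert-butyldimethylsilyl)oxy]phenyl}ethenyl]-6-[(triisopropylsilyl)oxy]benzonitrile
Conditions: Pd(OAc)2 (5 mol %), P(o-tol)3 (10 mol %), Et3N, MeCN, 80 °C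
Reagents that add atoms: none
Why: Heck reaction of a bromide activated by the para nitrile; syn insertion and syn beta-hydride elimination should give the (E)-stilbene.

Step 11
Reactants: 14 2-hydroxy-4-[(E)-2-{4-[(tert-butyldimethylsilyl)oxy]phenyl}ethenyl]-6-[(triisopropylsilyl)oxy]benzonitrile; 8 2-({2,4-bis[(tert-butyldimethylsilyl)oxy]phenyl}methoxy)-3-(hydroxymethyl)-6-[(triisopropylsilyl)oxy]benzonitrile
Product: 15 bis-nitrile in which the ring A phenol oxygen of 14 is bonded to the benzylic CH2 of 8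
Conditions: PPh3, DIAD, THF, 0 °C to rt
Reagents that add atoms: none
Why: Mitsunobu etherification of a 2-cyanophenol (well within the acidity range of the reaction) with a primary benzylic alcohol, neutral toward all silyl ethers.

Step 12
Reactants: 16 5-bromobenzene-1,3-diol
Product: 17 1-bromo-3,5-bis[(tert-butyldimethylsilyl)oxy]benzene
Conditions: TBSCl (2.4 equiv), imidazole, DMF, rt
Reagents that add atoms: tert-butyldimethylsilyl chloride, CC(C)(C)[Si](C)(C)Cl
Why: Standard imidazole-promoted silylation of two unhindered phenols.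

Step 13
Reactants: 17 1-bromo-3,5-bis[(tert-butyldimethylsilyl)oxy]benzene; 15 bis-nitrile
Product: 20 bis(N–H ketimine) in which each nitrile carbon of 15 has become C(=NH) bearing a 3,5-bis(silyloxy)phenyl group, via aryllithium 18 (not isolated), via bis(N-lithio ketimine) 19 (not isolated)
Conditions: 17 (3 equiv), t-BuLi (6 equiv), THF, −78 °C; then 15, −78 to 0 °C; AcOH in THF, −78 °C
Reagents that add atoms: none
Why: Bromine–lithium exchange followed by addition of the aryllithium to both nitriles should stop at the N-lithio ketimine, because the cylindrical C≡N group can be approached perpendicular to the ring plane despite two ortho substituents and the ketimine anion does not add a second nucleophile.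

Step 14
Reactants: 20 bis(N–H ketimine)
Product: 21 bis-hydrazone (both C=NH groups replaced by C=N–NH2)
Conditions: N2H4·H2O (excess), AcOH (cat.), EtOH/THF, 50 °C, argon
Reagents that add atoms: hydrazine, NN
Why: Transimination, in which the alpha-effect nucleophile adds to the protonated ketimine and ammonia is expelled, an exchange that should succeed for hindered diaryl ketimines whose parent ketones condense poorly; exclusion of air avoids diimide reduction of the stilbene.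

Step 15
Reactants: 21 bis-hydrazone
Product: 23 cis,cis nona-silyl ether with rings C and D closed, (2R,3S,2'R,3'S), via bis(diaryldiazomethane) 22 (not isolated)
Conditions: MnO2 (activated, excess), CH2Cl2, 0 °C, dark; then Rh2(PTAD)4 (2 mol %, whichever enantiomer delivers 23), −40 to 0 °C
Reagents that add atoms: none
Why: MnO2 dehydrogenates both hydrazones to the bis-diazo compound 22, and Rh2(PTAD)4 then expels N2 from each diazo group to give a donor/donor carbene of divalent rhodium that inserts into the ether C–H bond five atoms away through an asynchronous, hydride-transfer-like three-centre transition state, so each C2–C3 bond and each dihydrofuran is made in the same event. The closest known reaction is the enantioselective intramolecular 1,5 C–H insertion of diaryl carbenes generated from 2-(benzyloxy)benzophenone hydrazones, which gives cis-2,3-diaryl-2,3-dihydrobenzofurans. Ring C and ring D are each closed by 1,5-insertion to a five-membered ring made of the carbene carbon, two arene carbons, the ether oxygen and the former CH2 carbon. At each ring the carbene carbon becomes C3 (C3') with its configuration set by the chiral carboxylate pocket of the catalyst, C2 (C2') is set in the same transition state by which enantiotopic hydrogen is replaced, and the compact transition state places the two aryl groups cis; the two sites are remote and alike, so one catalyst should impose the same sense (3S, 3'S) on both. Site selectivity is needed against the second oxygen substituent ortho to each carbene carbon and is secured by making it a triisopropylsilyl ether, which has no C–H on the atom bonded to oxygen, while the reacting CH2 groups are doubly activated (alpha to oxygen, benzylic to an electron-rich ring). Chemoselectivity toward the stilbene rests on the low intermolecular reactivity of donor/donor carbenes and on the para position of the styryl group, which no intramolecular pathway can reach.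

Step 16
Reactants: 23 cis,cis nona-silyl ether
Product: 24 trans,trans nona-silyl ether, (2S,3S,2'S,3'S)
Conditions: CF3CO2H (10 equiv), CH2Cl2, 0 °C
Reagents that add atoms: none
Why: Acid-promoted reversible heterolysis of each benzylic C2–O bond (the cation is stabilised by the ortho,para-dioxygenated aryl group) and reclosure by the same phenol oxygen should give the thermodynamically favoured trans-2,3-diaryl rings with C3 and C3' untouched; the second oxygen on ring B stays silylated, so only the original oxygen can reclose.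

Step 17
Reactants: 24 trans,trans nona-silyl ether
Product: 25 gnetumontanin B
Conditions: Bu4NF/AcOH (1:1, excess), THF, 0 °C to rt, argon
Reagents that add atoms: none
Why: Fluoride cleavage of all nine aryl silyl ethers, buffered with acetic acid so that no phenoxide (and hence no quinone methide ring opening) is generated and the four stereocentres should be preserved.

**Compound list**

1 | 2,4-dihydroxybenzaldehyde | O=Cc1ccc(O)cc1O | starting material
2 | 2,4-bis[(tert-butyldimethylsilyl)oxy]benzaldehyde | O=Cc1ccc(O[Si](C)(C)C(C)(C)C)cc1O[Si](C)(C)C(C)(C)C | intermediate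
3 | {2,4-bis[(tert-butyldimethylsilyl)oxy]phenyl}methanol | OCc1ccc(O[Si](C)(C)C(C)(C)C)cc1O[Si](C)(C)C(C)(C)C | intermediate
4 | 2,6-dihydroxybenzonitrile | N#Cc1c(O)cccc1O | starting material
5 | 3-formyl-2,6-dihydroxybenzonitrile | N#Cc1c(O)ccc(C=O)c1O | intermediate
6 | 3-formyl-2-hydroxy-6-[(triisopropylsilyl)oxy]benzonitrile | N#Cc1c(O[Si](C(C)C)(C(C)C)C(C)C)ccc(C=O)c1O | intermediate
7 | 2-({2,4-bis[(tert-butyldimethylsilyl)oxy]phenyl}methoxy)-3-formyl-6-[(triisopropylsilyl)oxy]benzonitrile | N#Cc1c(O[Si](C(C)C)(C(C)C)C(C)C)ccc(C=O)c1OCc1ccc(O[Si](C)(C)C(C)(C)C)cc1O[Si](C)(C)C(C)(C)C | intermediate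
8 | 2-({2,4-bis[(tert-butyldimethylsilyl)oxy]phenyl}methoxy)-3-(hydroxymethyl)-6-[(triisopropylsilyl)oxy]benzonitrile | N#Cc1c(O[Si](C(C)C)(C(C)C)C(C)C)ccc(CO)c1OCc1ccc(O[Si](C)(C)C(C)(C)C)cc1O[Si](C)(C)C(C)(C)C | intermediate
9 | 4-bromo-2,6-difluorobenzonitrile | N#Cc1c(F)cc(Br)cc1F | starting material
10 | 4-bromo-2,6-dimethoxybenzonitrile | N#Cc1c(OC)cc(Br)cc1OC | intermediate
11 | 4-bromo-2,6-dihydroxybenzonitrile | N#Cc1c(O)cc(Br)cc1O | intermediate
12 | 4-bromo-2-hydroxy-6-[(triisopropylsilyl)oxy]benzonitrile | N#Cc1c(O)cc(Br)cc1O[Si](C(C)C)(C(C)C)C(C)C | intermediate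
13 | tert-butyldimethyl(4-vinylphenoxy)silane | C=Cc1ccc(O[Si](C)(C)C(C)(C)C)cc1 | starting material
14 | 2-hydroxy-4-[(E)-2-{4-[(tert-butyldimethylsilyl)oxy]phenyl}ethenyl]-6-[(triisopropylsilyl)oxy]benzonitrile | N#Cc1c(O)cc(/C=C/c2ccc(O[Si](C)(C)C(C)(C)C)cc2)cc1O[Si](C(C)C)(C(C)C)C(C)C | intermediate
15 | 2-({2,4-bis[(tert-butyldimethylsilyl)oxy]phenyl}methoxy)-3-{[2-cyano-5-[(E)-2-{4-[(tert-butyldimethylsilyl)oxy]phenyl}ethenyl]-3-[(triisopropylsilyl)oxy]phenoxy]methyl}-6-[(triisopropylsilyl)oxy]benzonitrile (bis-nitrile) | N#Cc1c(O[Si](C(C)C)(C(C)C)C(C)C)cc(/C=C/c2ccc(O[Si](C)(C)C(C)(C)C)cc2)cc1OCc1ccc(O[Si](C(C)C)(C(C)C)C(C)C)c(C#N)c1OCc1ccc(O[Si](C)(C)C(C)(C)C)cc1O[Si](C)(C)C(C)(C)C | intermediate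
16 | 5-bromobenzene-1,3-diol | Oc1cc(O)cc(Br)c1 | starting material
17 | 1-bromo-3,5-bis[(tert-butyldimethylsilyl)oxy]benzene | Brc1cc(O[Si](C)(C)C(C)(C)C)cc(O[Si](C)(C)C(C)(C)C)c1 | intermediate
18 | {3,5-bis[(tert-butyldimethylsilyl)oxy]phenyl}lithium | [Li]c1cc(O[Si](C)(C)C(C)(C)C)cc(O[Si](C)(C)C(C)(C)C)c1 | intermediate (not isolated)
19 | bis(N-lithio ketimine): 15 with each C≡N replaced by C(=NLi)[3,5-bis(tert-butyldimethylsilyloxy)phenyl] | [Li]N=C(c1cc(O[Si](C)(C)C(C)(C)C)cc(O[Si](C)(C)C(C)(C)C)c1)c1c(O[Si](C(C)C)(C(C)C)C(C)C)cc(/C=C/c2ccc(O[Si](C)(C)C(C)(C)C)cc2)cc1OCc1ccc(O[Si](C(C)C)(C(C)C)C(C)C)c(C(=N[Li])c2cc(O[Si](C)(C)C(C)(C)C)cc(O[Si](C)(C)C(C)(C)C)c2)c1OCc1ccc(O[Si](C)(C)C(C)(C)C)cc1O[Si](C)(C)C(C)(C)C | intermediate (not isolated)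
20 | bis(N–H ketimine): 15 with each C≡N replaced by C(=NH)[3,5-bis(tert-butyldimethylsilyloxy)phenyl] | N=C(c1cc(O[Si](C)(C)C(C)(C)C)cc(O[Si](C)(C)C(C)(C)C)c1)c1c(O[Si](C(C)C)(C(C)C)C(C)C)cc(/C=C/c2ccc(O[Si](C)(C)C(C)(C)C)cc2)cc1OCc1ccc(O[Si](C(C)C)(C(C)C)C(C)C)c(C(=N)c2cc(O[Si](C)(C)C(C)(C)C)cc(O[Si](C)(C)C(C)(C)C)c2)c1OCc1ccc(O[Si](C)(C)C(C)(C)C)cc1O[Si](C)(C)C(C)(C)C | intermediate
21 | bis-hydrazone: 20 with each C=NH replaced by C=N–NH2 | NN=C(c1cc(O[Si](C)(C)C(C)(C)C)cc(O[Si](C)(C)C(C)(C)C)c1)c1c(O[Si](C(C)C)(C(C)C)C(C)C)cc(/C=C/c2ccc(O[Si](C)(C)C(C)(C)C)cc2)cc1OCc1ccc(O[Si](C(C)C)(C(C)C)C(C)C)c(C(=NN)c2cc(O[Si](C)(C)C(C)(C)C)cc(O[Si](C)(C)C(C)(C)C)c2)c1OCc1ccc(O[Si](C)(C)C(C)(C)C)cc1O[Si](C)(C)C(C)(C)C | intermediate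
22 | bis(diaryldiazomethane): 21 with each C=N–NH2 replaced by C=N2 | [N-]=[N+]=C(c1cc(O[Si](C)(C)C(C)(C)C)cc(O[Si](C)(C)C(C)(C)C)c1)c1c(O[Si](C(C)C)(C(C)C)C(C)C)cc(/C=C/c2ccc(O[Si](C)(C)C(C)(C)C)cc2)cc1OCc1ccc(O[Si](C(C)C)(C(C)C)C(C)C)c(C(=[N+]=[N-])c2cc(O[Si](C)(C)C(C)(C)C)cc(O[Si](C)(C)C(C)(C)C)c2)c1OCc1ccc(O[Si](C)(C)C(C)(C)C)cc1O[Si](C)(C)C(C)(C)C | intermediate (not isolated)
23 | (2R,3S)-2-[(2R,3S)-2-{2,4-bis[(tert-butyldimethylsilyl)oxy]phenyl}-3-{3,5-bis[(tert-butyldimethylsilyl)oxy]phenyl}-4-[(triisopropylsilyl)oxy]-2,3-dihydro-1-benzofuran-7-yl]-3-{3,5-bis[(tert-butyldimethylsilyl)oxy]phenyl}-6-[(E)-2-{4-[(tert-butyldimethylsilyl)oxy]phenyl}ethenyl]-4-[(triisopropylsilyl)oxy]-2,3-dihydro-1-benzofuran (both rings cis) | CC(C)(C)[Si](C)(C)Oc1ccc(/C=C/c2cc(O[Si](C(C)C)(C(C)C)C(C)C)c3c(c2)O[C@@H](c2ccc(O[Si](C(C)C)(C(C)C)C(C)C)c4c2O[C@@H](c2ccc(O[Si](C)(C)C(C)(C)C)cc2O[Si](C)(C)C(C)(C)C)[C@H]4c2cc(O[Si](C)(C)C(C)(C)C)cc(O[Si](C)(C)C(C)(C)C)c2)[C@H]3c2cc(O[Si](C)(C)C(C)(C)C)cc(O[Si](C)(C)C(C)(C)C)c2)cc1 | intermediate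
24 | (2S,3S)-2-[(2S,3S)-…]-… isomer of 23 (both rings trans; nona-silyl ether of the target) | CC(C)(C)[Si](C)(C)Oc1ccc(/C=C/c2cc(O[Si](C(C)C)(C(C)C)C(C)C)c3c(c2)O[C@H](c2ccc(O[Si](C(C)C)(C(C)C)C(C)C)c4c2O[C@H](c2ccc(O[Si](C)(C)C(C)(C)C)cc2O[Si](C)(C)C(C)(C)C)[C@H]4c2cc(O[Si](C)(C)C(C)(C)C)cc(O[Si](C)(C)C(C)(C)C)c2)[C@H]3c2cc(O[Si](C)(C)C(C)(C)C)cc(O[Si](C)(C)C(C)(C)C)c2)cc1 | intermediate
25 | gnetumontanin B, (2S,3S)-2-[(2S,3S)-3-(3,5-dihydroxyphenyl)-2-(2,4-dihydroxyphenyl)-4-hydroxy-2,3-dihydro-1-benzofuran-7-yl]-3-(3,5-dihydroxyphenyl)-6-[(E)-2-(4-hydroxyphenyl)ethenyl]-2,3-dihydro-1-benzofuran-4-ol | Oc1ccc(/C=C/c2cc(O)c3c(c2)O[C@H](c2ccc(O)c4c2O[C@H](c2ccc(O)cc2O)[C@H]4c2cc(O)cc(O)c2)[C@H]3c2cc(O)cc(O)c2)cc1 | target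

**Totals and risks**

Total step count: 17. Longest linear sequence: 10 steps (steps 3, 4, 5, 6, 11, 13, 14, 15, 16, 17).

Most likely to fail:

1. Step 15 (twofold C–H insertion). Carbene formation at diazo carbons flanked by two ortho oxygen substituents may be slow, leaving time for azine formation between diazo groups. Once the first ring is in place, the second insertion may also escape catalyst control (mismatched double induction) and give cis-ring diastereomers. The fallback closes the rings one at a time, so that each insertion can be run on a mono-diazo compound and given its own catalyst. It sets out from 8. Silylation of the primary alcohol (TBSCl, imidazole) gives the benzylic silyl ether F1. Addition of aryllithium 18 gives the N-lithio ketimine F2 and, after acetic acid, the N–H ketimine F3. Hydrazine exchange gives the hydrazone F4, MnO2 gives the diazo compound F5, and Rh2(PTAD)4, used as whichever enantiomer sets the (2R,3S) configuration, gives the cis ring D silyl ether F6. Pyridinium tosylate in MeOH removes only the primary alkyl silyl ether to give the ring D benzylic alcohol F7. Mitsunobu coupling with 14 gives the ring D nitrile F8. Addition of 18 gives the N-lithio ketimine F9 and then the N–H ketimine F10; hydrazine gives the hydrazone F11 and MnO2 the diazo compound F12. Insertion with the rhodium catalyst best matched to this substrate closes ring C, and the route is rejoined at 23.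

2. Step 13 (double aryllithium addition). The aryllithium may attack the ring instead of the nitrile carbon, displacing an ortho alkoxy or silyloxy group activated by the nitrile, or may attack silicon; the second addition may also stall. The fallback changes the electrophile from nitrile to aldehyde. It sets out from 15. Reduction with i-Bu2AlH (toluene, −78 °C; aqueous potassium sodium tartrate) gives the bis-aldehyde F13. Addition of 18 at −78 °C gives the bis(diarylmethanol) F14 as a mixture of diastereomers. Oxidation with MnO2 gives the bis(diaryl ketone) F15. Condensation with hydrazine hydrate and acetic acid in n-butanol with heating rejoins the route at 21.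

3. Step 16 (cis-to-trans equilibration). With silyloxy donors on the stabilising aryl groups, ionisation of the benzylic C2–O bonds may be slow. The acid strength then needed may protonate the stilbene or erode C3 by elimination and reprotonation. The fallback unmasks most phenols before equilibrating. It sets out from 23. KHF2 in MeOH at rt should cleave the seven aryl tert-butyldimethylsilyl ethers and spare the two flanked triisopropylsilyl ethers, giving the cis,cis heptaphenol F16. Mild acid (pyridinium tosylate, MeOH/THF, 40 °C) then equilibrates both rings through quinone-methide-type ring opening assisted by the free ortho and para hydroxyls; the retained silyl ether on ring B still blocks reclosure through the wrong oxygen. This gives the trans,trans heptaphenol F17, and Bu4NF/AcOH rejoins the route at 25.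

**Further compounds**

F1 | step 15 | 2-({2,4-bis[(tert-butyldimethylsilyl)oxy]phenyl}methoxy)-3-{[(tert-butyldimethylsilyl)oxy]methyl}-6-[(triisopropylsilyl)oxy]benzonitrile | N#Cc1c(O[Si](C(C)C)(C(C)C)C(C)C)ccc(CO[Si](C)(C)C(C)(C)C)c1OCc1ccc(O[Si](C)(C)C(C)(C)C)cc1O[Si](C)(C)C(C)(C)C
F2 | step 15 | N-lithio ketimine from F1 and 18 | [Li]N=C(c1cc(O[Si](C)(C)C(C)(C)C)cc(O[Si](C)(C)C(C)(C)C)c1)c1c(O[Si](C(C)C)(C(C)C)C(C)C)ccc(CO[Si](C)(C)C(C)(C)C)c1OCc1ccc(O[Si](C)(C)C(C)(C)C)cc1O[Si](C)(C)C(C)(C)C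
F3 | step 15 | N–H ketimine from F2 | N=C(c1cc(O[Si](C)(C)C(C)(C)C)cc(O[Si](C)(C)C(C)(C)C)c1)c1c(O[Si](C(C)C)(C(C)C)C(C)C)ccc(CO[Si](C)(C)C(C)(C)C)c1OCc1ccc(O[Si](C)(C)C(C)(C)C)cc1O[Si](C)(C)C(C)(C)C
F4 | step 15 | hydrazone from F3 | NN=C(c1cc(O[Si](C)(C)C(C)(C)C)cc(O[Si](C)(C)C(C)(C)C)c1)c1c(O[Si](C(C)C)(C(C)C)C(C)C)ccc(CO[Si](C)(C)C(C)(C)C)c1OCc1ccc(O[Si](C)(C)C(C)(C)C)cc1O[Si](C)(C)C(C)(C)C
F5 | step 15 | diazo compound from F4 | [N-]=[N+]=C(c1cc(O[Si](C)(C)C(C)(C)C)cc(O[Si](C)(C)C(C)(C)C)c1)c1c(O[Si](C(C)C)(C(C)C)C(C)C)ccc(CO[Si](C)(C)C(C)(C)C)c1OCc1ccc(O[Si](C)(C)C(C)(C)C)cc1O[Si](C)(C)C(C)(C)C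
F6 | step 15 | (2R,3S)-2-{2,4-bis[(tert-butyldimethylsilyl)oxy]phenyl}-3-{3,5-bis[(tert-butyldimethylsilyl)oxy]phenyl}-7-{[(tert-butyldimethylsilyl)oxy]methyl}-4-[(triisopropylsilyl)oxy]-2,3-dihydro-1-benzofuran (cis) | CC(C)(C)[Si](C)(C)OCc1ccc(O[Si](C(C)C)(C(C)C)C(C)C)c2c1O[C@@H](c1ccc(O[Si](C)(C)C(C)(C)C)cc1O[Si](C)(C)C(C)(C)C)[C@H]2c1cc(O[Si](C)(C)C(C)(C)C)cc(O[Si](C)(C)C(C)(C)C)c1
F7 | step 15 | [(2R,3S)-2-{2,4-bis[(tert-butyldimethylsilyl)oxy]phenyl}-3-{3,5-bis[(tert-butyldimethylsilyl)oxy]phenyl}-4-[(triisopropylsilyl)oxy]-2,3-dihydro-1-benzofuran-7-yl]methanol | OCc1ccc(O[Si](C(C)C)(C(C)C)C(C)C)c2c1O[C@@H](c1ccc(O[Si](C)(C)C(C)(C)C)cc1O[Si](C)(C)C(C)(C)C)[C@H]2c1cc(O[Si](C)(C)C(C)(C)C)cc(O[Si](C)(C)C(C)(C)C)c1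
F8 | step 15 | aryl ether of F7 with the phenol oxygen of 14 (ring D closed, ring A nitrile) | N#Cc1c(O[Si](C(C)C)(C(C)C)C(C)C)cc(/C=C/c2ccc(O[Si](C)(C)C(C)(C)C)cc2)cc1OCc1ccc(O[Si](C(C)C)(C(C)C)C(C)C)c2c1O[C@@H](c1ccc(O[Si](C)(C)C(C)(C)C)cc1O[Si](C)(C)C(C)(C)C)[C@H]2c1cc(O[Si](C)(C)C(C)(C)C)cc(O[Si](C)(C)C(C)(C)C)c1
F9 | step 15 | N-lithio ketimine from F8 and 18 | [Li]N=C(c1cc(O[Si](C)(C)C(C)(C)C)cc(O[Si](C)(C)C(C)(C)C)c1)c1c(O[Si](C(C)C)(C(C)C)C(C)C)cc(/C=C/c2ccc(O[Si](C)(C)C(C)(C)C)cc2)cc1OCc1ccc(O[Si](C(C)C)(C(C)C)C(C)C)c2c1O[C@@H](c1ccc(O[Si](C)(C)C(C)(C)C)cc1O[Si](C)(C)C(C)(C)C)[C@H]2c1cc(O[Si](C)(C)C(C)(C)C)cc(O[Si](C)(C)C(C)(C)C)c1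
F10 | step 15 | N–H ketimine from F9 | N=C(c1cc(O[Si](C)(C)C(C)(C)C)cc(O[Si](C)(C)C(C)(C)C)c1)c1c(O[Si](C(C)C)(C(C)C)C(C)C)cc(/C=C/c2ccc(O[Si](C)(C)C(C)(C)C)cc2)cc1OCc1ccc(O[Si](C(C)C)(C(C)C)C(C)C)c2c1O[C@@H](c1ccc(O[Si](C)(C)C(C)(C)C)cc1O[Si](C)(C)C(C)(C)C)[C@H]2c1cc(O[Si](C)(C)C(C)(C)C)cc(O[Si](C)(C)C(C)(C)C)c1
F11 | step 15 | hydrazone from F10 | NN=C(c1cc(O[Si](C)(C)C(C)(C)C)cc(O[Si](C)(C)C(C)(C)C)c1)c1c(O[Si](C(C)C)(C(C)C)C(C)C)cc(/C=C/c2ccc(O[Si](C)(C)C(C)(C)C)cc2)cc1OCc1ccc(O[Si](C(C)C)(C(C)C)C(C)C)c2c1O[C@@H](c1ccc(O[Si](C)(C)C(C)(C)C)cc1O[Si](C)(C)C(C)(C)C)[C@H]2c1cc(O[Si](C)(C)C(C)(C)C)cc(O[Si](C)(C)C(C)(C)C)c1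
F12 | step 15 | diazo compound from F11 | [N-]=[N+]=C(c1cc(O[Si](C)(C)C(C)(C)C)cc(O[Si](C)(C)C(C)(C)C)c1)c1c(O[Si](C(C)C)(C(C)C)C(C)C)cc(/C=C/c2ccc(O[Si](C)(C)C(C)(C)C)cc2)cc1OCc1ccc(O[Si](C(C)C)(C(C)C)C(C)C)c2c1O[C@@H](c1ccc(O[Si](C)(C)C(C)(C)C)cc1O[Si](C)(C)C(C)(C)C)[C@H]2c1cc(O[Si](C)(C)C(C)(C)C)cc(O[Si](C)(C)C(C)(C)C)c1
F13 | step 13 | bis-aldehyde: 15 with each C≡N replaced by CH=O | O=Cc1c(O[Si](C(C)C)(C(C)C)C(C)C)cc(/C=C/c2ccc(O[Si](C)(C)C(C)(C)C)cc2)cc1OCc1ccc(O[Si](C(C)C)(C(C)C)C(C)C)c(C=O)c1OCc1ccc(O[Si](C)(C)C(C)(C)C)cc1O[Si](C)(C)C(C)(C)C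
F14 | step 13 | bis(diarylmethanol): F13 with each CH=O replaced by CH(OH)[3,5-bis(tert-butyldimethylsilyloxy)phenyl], mixture of diastereomers | OC(c1cc(O[Si](C)(C)C(C)(C)C)cc(O[Si](C)(C)C(C)(C)C)c1)c1c(O[Si](C(C)C)(C(C)C)C(C)C)cc(/C=C/c2ccc(O[Si](C)(C)C(C)(C)C)cc2)cc1OCc1ccc(O[Si](C(C)C)(C(C)C)C(C)C)c(C(O)c2cc(O[Si](C)(C)C(C)(C)C)cc(O[Si](C)(C)C(C)(C)C)c2)c1OCc1ccc(O[Si](C)(C)C(C)(C)C)cc1O[Si](C)(C)C(C)(C)C
F15 | step 13 | bis(diaryl ketone): F14 with each CH(OH) oxidised to C=O | O=C(c1cc(O[Si](C)(C)C(C)(C)C)cc(O[Si](C)(C)C(C)(C)C)c1)c1c(O[Si](C(C)C)(C(C)C)C(C)C)cc(/C=C/c2ccc(O[Si](C)(C)C(C)(C)C)cc2)cc1OCc1ccc(O[Si](C(C)C)(C(C)C)C(C)C)c(C(=O)c2cc(O[Si](C)(C)C(C)(C)C)cc(O[Si](C)(C)C(C)(C)C)c2)c1OCc1ccc(O[Si](C)(C)C(C)(C)C)cc1O[Si](C)(C)C(C)(C)C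
F16 | step 16 | cis,cis (2R,3S,2'R,3'S) heptaphenol retaining the two triisopropylsilyl ethers on rings A and B | Oc1ccc(/C=C/c2cc(O[Si](C(C)C)(C(C)C)C(C)C)c3c(c2)O[C@@H](c2ccc(O[Si](C(C)C)(C(C)C)C(C)C)c4c2O[C@@H](c2ccc(O)cc2O)[C@H]4c2cc(O)cc(O)c2)[C@H]3c2cc(O)cc(O)c2)cc1
F17 | step 16 | trans,trans (2S,3S,2'S,3'S) heptaphenol retaining the two triisopropylsilyl ethers on rings A and B | Oc1ccc(/C=C/c2cc(O[Si](C(C)C)(C(C)C)C(C)C)c3c(c2)O[C@H](c2ccc(O[Si](C(C)C)(C(C)C)C(C)C)c4c2O[C@H](c2ccc(O)cc2O)[C@H]4c2cc(O)cc(O)c2)[C@H]3c2cc(O)cc(O)c2)cc1
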